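**Strategy.** In the cyclopentenone ring, C1 (C=O) and C4 (CH–OAc) both carry oxygen and lie 1,4 to each other across C2=C3, with the fully substituted carbinol C5 between them on the other side of the ring. This pattern is read as an opened endoperoxide, so the C1–O and C4–O bonds are both disconnected to one molecule of singlet oxygen. Its [4+2] addition to a 5,5-disubstituted cyclopentadiene makes both bonds at once, closes the 2,3-dioxabicyclo[2.2.1]heptene and sets both oxygens cis to the C5 oxygen. The diene is the spiro-acetonide of the C5/C1' diol, with (S)-C1' taken from methyl (S)-glycidate; its rigid dioxolane also differentiates the two bridgeheads for the later ring opening.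

Key step: step 7

Remark on locants: target atoms C1 (C=O), C2=C3, C4 (CH–OAc), C5 (C–OH) and C1' correspond to C6, C7=C8, C9, C5 and C4 of the 1,3-dioxaspiro[4.4]nonane intermediates.
Assumption: endoperoxide 16 is thermally labile and is therefore handled only as a cold solution between steps 7 and 8.

**Route**

Step 1
Reactants: 1 methyl (2S)-oxirane-2-carboxylate; 2 1-bromotridecane
Product: 4 methyl (2S)-2-hydroxyhexadecanoate, via tridecylmagnesium bromide 3 (not isolated)
Conditions: 2, Mg turnings, THF, 45 °C; then added to 1 and CuI (10 mol%), THF, −78 → −30 °C; aq. NH4Cl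
Reagents that add atoms: 1-bromotridecane, CCCCCCCCCCCCCBr
Why: Copper-catalysed Grignard opening of the glycidate at its unsubstituted C3 (SN2) should outrun carbonyl addition at low temperature and does not touch C2, so the (S) centre of 1 becomes the carbinol carbon that ends as C1'.

Step 2
Reactants: 4 methyl (2S)-2-hydroxyhexadecanoate; 5 allylmagnesium bromide
Product: 7 (5S)-4-(prop-2-en-1-yl)nonadec-1-ene-4,5-diol, via allyl ketone 6 (not isolated)
Conditions: allylMgBr (3.5 equiv), Et2O/THF, 0 °C → rt; aq. NH4Cl
Reagents that add atoms: allylmagnesium bromide, C=CC[Mg]Br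
Why: Double Grignard addition to the ester (the first equivalent only deprotonates the hydroxyl) should proceed without enolising the α-alkoxide centre, and the new carbinol carbon carries two identical allyl groups and is not stereogenic.

Step 3
Reactants: 7 (5S)-4-(prop-2-en-1-yl)nonadec-1-ene-4,5-diol
Product: 8 1-[(1S)-1-hydroxypentadecyl]cyclopent-3-en-1-ol
Conditions: (H2IMes)(PCy3)Cl2Ru=CHPh (second-generation Grubbs catalyst, 2 mol%), CH2Cl2, 40 °C
Reagents that add atoms: none
Why: Ring-closing metathesis of the 1,6-diene to a cyclopentene is favoured by the quaternary carbinol carbon and tolerates free hydroxyls, and no stereocentre is involved.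

Step 4
Reactants: 8 1-[(1S)-1-hydroxypentadecyl]cyclopent-3-en-1-ol; 9 2,2-dimethoxypropane
Product: 10 (4S)-2,2-dimethyl-4-tetradecyl-1,3-dioxaspiro[4.4]non-7-ene
Conditions: Me2C(OMe)2 (3 equiv), pyridinium p-toluenesulfonate (5 mol%), CH2Cl2, rt
Reagents that add atoms: 2,2-dimethoxypropane, COC(C)(C)OC
Why: Acid-catalysed transketalisation of the 1,2-diol should give the five-membered isopropylidene ketal without breaking a bond at the stereocentre.

Step 5
Reactants: 10 (4S)-2,2-dimethyl-4-tetradecyl-1,3-dioxaspiro[4.4]non-7-ene; 11 bromine
Product: 12 trans-7,8-dibromide: (4S,7R,8R)-7,8-dibromo-2,2-dimethyl-4-tetradecyl-1,3-dioxaspiro[4.4]nonane plus its (4S,7S,8S) isomer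
Conditions: Br2 (1.05 equiv), CH2Cl2, −78 °C; aq. Na2S2O3/NaHCO3
Reagents that add atoms: bromine, BrBr
Why: Anti addition through the bromonium ion gives the trans-dibromide, and since both trans diastereomers lead to the same diene no selectivity is needed.

Step 6
Reactants: 12 trans-7,8-dibromide
Product: 14 (4S)-2,2-dimethyl-4-tetradecyl-1,3-dioxaspiro[4.4]nona-6,8-diene, via allylic bromide 13 (not isolated)
Conditions: KOtBu (3 equiv), 18-crown-6 (10 mol%), THF, 0 °C → rt; cold pentane/water work-up, used at once
Reagents that add atoms: none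
Why: Two successive anti E2 eliminations, each using a hydrogen on C6 or C9 next to the quaternary spiro carbon, should give the 6,8-diene, which cannot isomerise by hydrogen shift because C5 bears no hydrogen.

Step 7
Reactants: 14 (4S)-2,2-dimethyl-4-tetradecyl-1,3-dioxaspiro[4.4]nona-6,8-diene; 15 oxygen
Product: 16 (5'S)-2',2'-dimethyl-5'-tetradecylspiro[2,3-dioxabicyclo[2.2.1]hept-5-ene-7,4'-[1,3]dioxolane] having the O–O bridge on the side of the dioxolane oxygen bound to the spiro carbon (O1 of 14) while the C=C bridge faces the tetradecyl-bearing carbon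
Conditions: O2, 5,10,15,20-tetraphenylporphyrin (0.5 mol%), visible light, CH2Cl2, −78 °C; solution kept at −78 °C for step 8
Reagents that add atoms: oxygen, O=O
Why: Sensitised singlet oxygen adds to the s-cis-locked diene in a concerted suprafacial hetero-Diels–Alder reaction that forms the C6–O and C9–O bonds (C1–O and C4–O of the target) together; the closest known reaction type is the dye-sensitised photooxygenation of cyclopentadienes, spiro-cyclopentadienes included, to 2,3-dioxabicyclo[2.2.1]hept-5-enes. The one new ring, the six-membered 3,6-dihydro-1,2-dioxine that bridges C6 and C9, is closed by this intermolecular [4+2] cycloaddition and not by a cyclisation. The two bridgehead stereocentres are cis because the addition is suprafacial, and the spiro carbon C5 becomes stereogenic with its sense set by the diene face that is attacked. Attack on the face syn to O1 is expected because cyclopentadienes with a heteroatom on the sp3 carbon take dienophiles on the heteroatom face and because the dioxolane shows only its bare ring oxygen to that face while the other face carries the C4–H/C4–tetradecyl arm. Facial selectivity is the only selectivity needed: the regiochemistry is fixed by the diene termini, no ene reaction can compete since C5 has no hydrogen, and −78 °C holds back diene dimerisation and rearrangement of the endoperoxide.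

Step 8
Reactants: 16 spiro endoperoxide
Product: 17 (4S,5R,9S)-9-hydroxy-2,2-dimethyl-4-tetradecyl-1,3-dioxaspiro[4.4]non-7-en-6-one (9-OH cis to O1)
Conditions: Et3N (1.2 equiv), CH2Cl2, −78 → −30 °C
Reagents that add atoms: none
Why: In this Kornblum–DeLaMare rearrangement the amine removes a bridgehead hydrogen anti-periplanar to the O–O bond, and because the dioxolane lies in the local mirror plane of the bicycle and holds the tetradecyl chain over one bridgehead, the exposed proton on the C4–H side should be taken, which makes that carbon the C6 carbonyl (C1 of the target) while the C9 carbinol keeps its configuration.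

Step 9
Reactants: 17 cis-hydroxy enone; 18 acetic acid
Product: 19 (4S,5S,9R)-2,2-dimethyl-6-oxo-4-tetradecyl-1,3-dioxaspiro[4.4]non-7-en-9-yl acetate (9-OAc trans to O1)
Conditions: PPh3 (2 equiv), DIAD (2 equiv), AcOH (2 equiv), toluene, 0 °C → rt (PPh3/DIAD premixed)
Reagents that add atoms: acetic acid, CC(=O)O
Why: In this Mitsunobu esterification acetate should displace the activated allylic oxygen at C9 by SN2 with inversion, turning the cis carbinol into the trans acetate, since the SN2' terminus is the deactivated α-carbon of the enone and C5 offers no hydrogen for elimination.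

Step 10
Reactants: 19 trans-acetoxy enone acetonide
Product: 20 (1R,5S)-5-hydroxy-5-[(1S)-1-hydroxypentadecyl]-4-oxocyclopent-2-en-1-yl acetate
Conditions: TFA/H2O (9:1), CH2Cl2, 0 °C → rt
Reagents that add atoms: none
Why: Acid hydrolysis of the isopropylidene ketal through its oxocarbenium ion should release acetone and the C5/C1' diol without breaking a C–O bond at a stereocentre, the acetate being stable to cold aqueous acid.

Step 11
Reactants: 20 diol monoacetate; 21 acetic anhydride
Product: 22 (1S)-1-[(1S,2R)-2-acetoxy-1-hydroxy-5-oxocyclopent-3-en-1-yl]pentadecyl acetate (the target; (4R,5S)-4-acetoxy-5-[(1S)-1-acetoxypentadecyl]-5-hydroxycyclopent-2-en-1-one)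
Conditions: Ac2O (1.5 equiv), pyridine, 4-(dimethylamino)pyridine (5 mol%), CH2Cl2, 0 °C → rt
Reagents that add atoms: acetic anhydride, CC(=O)OC(C)=O
Why: Acylation should take the secondary C1' hydroxyl with retention and leave the tertiary, ketone-flanked C5 hydroxyl free, and a prior 1,3-acetyl shift between the C4 and C1' oxygens would end in the same diacetate.

**Compound list**

1 | methyl (2S)-oxirane-2-carboxylate | COC(=O)[C@@H]1CO1 | starting material
2 | 1-bromotridecane | CCCCCCCCCCCCCBr | starting material
3 | tridecylmagnesium bromide | CCCCCCCCCCCCC[Mg]Br | intermediate (not isolated)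
4 | methyl (2S)-2-hydroxyhexadecanoate | CCCCCCCCCCCCCC[C@H](O)C(=O)OC | intermediate
5 | allylmagnesium bromide | C=CC[Mg]Br | starting material
6 | (5S)-5-hydroxynonadec-1-en-4-one (allyl ketone, present as its bromomagnesium alkoxide) | CCCCCCCCCCCCCC[C@H](O)C(=O)CC=C | intermediate (not isolated)
7 | (5S)-4-(prop-2-en-1-yl)nonadec-1-ene-4,5-diol | CCCCCCCCCCCCCC[C@H](O)C(O)(CC=C)CC=C | intermediate
8 | 1-[(1S)-1-hydroxypentadecyl]cyclopent-3-en-1-ol | CCCCCCCCCCCCCC[C@H](O)C1(O)CC=CC1 | intermediate
9 | 2,2-dimethoxypropane | COC(C)(C)OC | starting material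
10 | (4S)-2,2-dimethyl-4-tetradecyl-1,3-dioxaspiro[4.4]non-7-ene | CCCCCCCCCCCCCC[C@@H]1OC(C)(C)OC12CC=CC2 | intermediate
11 | bromine | BrBr | starting material
12 | (4S,7R,8R)-7,8-dibromo-2,2-dimethyl-4-tetradecyl-1,3-dioxaspiro[4.4]nonane (trans; the (4S,7S,8S) trans isomer forms alongside and converges) | CCCCCCCCCCCCCC[C@@H]1OC(C)(C)OC12C[C@@H](Br)[C@H](Br)C2 | intermediate
13 | (4S)-8-bromo-2,2-dimethyl-4-tetradecyl-1,3-dioxaspiro[4.4]non-6-ene (allylic bromide; mixture at C5/C8, all converge) | CCCCCCCCCCCCCC[C@@H]1OC(C)(C)OC12C=CC(Br)C2 | intermediate (not isolated)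
14 | (4S)-2,2-dimethyl-4-tetradecyl-1,3-dioxaspiro[4.4]nona-6,8-diene | CCCCCCCCCCCCCC[C@@H]1OC(C)(C)OC12C=CC=C2 | intermediate
15 | oxygen | O=O | starting material
16 | (5'S)-2',2'-dimethyl-5'-tetradecylspiro[2,3-dioxabicyclo[2.2.1]hept-5-ene-7,4'-[1,3]dioxolane], O–O bridge syn to the spiro-bound dioxolane oxygen | CCCCCCCCCCCCCC[C@@H]1OC(C)(C)O[C@]12[C@@H]3C=C[C@H]2OO3 | intermediate
17 | (4S,5R,9S)-9-hydroxy-2,2-dimethyl-4-tetradecyl-1,3-dioxaspiro[4.4]non-7-en-6-one | CCCCCCCCCCCCCC[C@@H]1OC(C)(C)O[C@]12[C@@H](O)C=CC2=O | intermediate
18 | acetic acid | CC(=O)O | starting material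
19 | (4S,5S,9R)-2,2-dimethyl-6-oxo-4-tetradecyl-1,3-dioxaspiro[4.4]non-7-en-9-yl acetate | CCCCCCCCCCCCCC[C@@H]1OC(C)(C)O[C@]12[C@H](OC(C)=O)C=CC2=O | intermediate
20 | (1R,5S)-5-hydroxy-5-[(1S)-1-hydroxypentadecyl]-4-oxocyclopent-2-en-1-yl acetate | CCCCCCCCCCCCCC[C@H](O)[C@]1(O)[C@H](OC(C)=O)C=CC1=O | intermediate
21 | acetic anhydride | CC(=O)OC(C)=O | starting material
22 | (1S)-1-[(1S,2R)-2-acetoxy-1-hydroxy-5-oxocyclopent-3-en-1-yl]pentadecyl acetate | CCCCCCCCCCCCCC[C@H](OC(C)=O)[C@@]1(O)C(=O)C=C[C@H]1OC(C)=O | target

**Count**

Total steps: 11. Longest linear sequence: 11 steps (1 and 2 to 22).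

**Steps most likely to fail**

Step 7. The process at risk is attack of singlet oxygen on the diene face syn to the C4 arm in competition with the O1 face, together with rearrangement of the endoperoxide if the solution warms. The fallback sets out from 14 and comes back at 19; it makes the route convergent in the face of attack. The photooxygenation mixture is carried unseparated through the amine-induced rearrangement of step 8. The anti adduct, (5'S)-2',2'-dimethyl-5'-tetradecylspiro[2,3-dioxabicyclo[2.2.1]hept-5-ene-7,4'-[1,3]dioxolane] with the O–O bridge syn to the tetradecyl-bearing carbon F1, should lose the bridgehead proton on the C4–H side as 16 does. This gives the trans hydroxy enone (4S,5R,9R)-9-hydroxy-2,2-dimethyl-4-tetradecyl-1,3-dioxaspiro[4.4]non-7-en-6-one F2, a diastereomer of 17 that should separate on silica. F2 already has the C9 oxygen on the required face and is acetylated with retention (Ac2O, pyridine, 4-(dimethylamino)pyridine, CH2Cl2, 0 °C) to 19, while 17 goes on through step 9.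

Step 8. The process at risk is loss of the bridgehead proton on the chain side in competition with the one on the C4–H side, which would lead to the C5-epimeric ring, or thermal rearrangement of 16 before deprotonation. The fallback sets out from 16 and comes back at 17; it replaces the base-induced fragmentation by reduction followed by a sterically demanding oxidation. Thiourea (MeOH/CH2Cl2, −78 °C → rt) should reduce the O–O bond to the stable cis-ene-diol (4S,6R,9S)-2,2-dimethyl-4-tetradecyl-1,3-dioxaspiro[4.4]non-7-ene-6,9-diol F3, with both hydroxyls cis to O1. Oxidation with 2,2,6,6-tetramethylpiperidin-1-oxyl (10 mol%) and PhI(OAc)2 (1.05 equiv) in CH2Cl2 removes a carbinol hydrogen by hydride transfer to a bulky oxoammonium ion. Both carbinol hydrogens sit on the C4 face, C6–H beside C4–H and C9–H under the tetradecyl chain, so the oxidant should take C6–H and give 17.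

Step 9. The process at risk is slow backside attack of acetate at C9, which is flanked by the quaternary spiro carbon and lies under the tetradecyl chain on the face the nucleophile must use, so that the alcohol is recovered or acylated with retention. The fallback sets out from 17 and comes back at 19; it resets C9 by hydride delivery and needs no substitution at carbon. MnO2 (CH2Cl2, rt) should give the ene-dione (4S)-2,2-dimethyl-4-tetradecyl-1,3-dioxaspiro[4.4]non-7-ene-6,9-dione F4. Corey–Bakshi–Shibata reduction ((S)-2-methyl-CBS-oxazaborolidine, 10 mol%, BH3·SMe2, toluene, −78 °C) delivers hydride from the open O1 face. With the quaternary spiro carbon as the larger flank, the (S)-catalyst should select the C9 carbonyl and give the trans hydroxy enone F2. Acetylation (Ac2O, pyridine) then gives 19.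

**Further compounds**

F1 | step 7 | (5'S)-2',2'-dimethyl-5'-tetradecylspiro[2,3-dioxabicyclo[2.2.1]hept-5-ene-7,4'-[1,3]dioxolane], O–O bridge syn to the tetradecyl-bearing dioxolane carbon | CCCCCCCCCCCCCC[C@@H]1OC(C)(C)O[C@@]12[C@@H]3C=C[C@H]2OO3
F2 | step 7 | (4S,5R,9R)-9-hydroxy-2,2-dimethyl-4-tetradecyl-1,3-dioxaspiro[4.4]non-7-en-6-one | CCCCCCCCCCCCCC[C@@H]1OC(C)(C)O[C@]12[C@H](O)C=CC2=O
F3 | step 8 | (4S,6R,9S)-2,2-dimethyl-4-tetradecyl-1,3-dioxaspiro[4.4]non-7-ene-6,9-diol, both hydroxyls cis to O1 | CCCCCCCCCCCCCC[C@@H]1OC(C)(C)O[C@]12[C@@H](O)C=C[C@H]2O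
F4 | step 9 | (4S)-2,2-dimethyl-4-tetradecyl-1,3-dioxaspiro[4.4]non-7-ene-6,9-dione | CCCCCCCCCCCCCC[C@@H]1OC(C)(C)OC12C(=O)C=CC2=O
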